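**Retrosynthetic overview**

1. The target is cut back to its bis-MOM ether, and that to a C6-unsubstituted chromene plus the Weinreb amide of 4-(methoxymethoxy)benzoic acid; the two are joined by directed lithiation at C6.
2. The chromene is cut at C8a–O1, C4a–C4 and O1–C2 to an aryne (formal triple bond C4a–C8a) and 3-methylbut-2-enal; the aryne is released from an ortho-silyl aryl triflate.
3. The strategy rests on this feature: the pyran ring is fused to the benzene ring through the adjacent carbons C8a (bonded to O1) and C4a (bonded to C4), and C4a stands next to the methoxy-bearing C5, which polarizes the aryne so that oxygen goes to C8a and carbon to C4a. C2 with its two methyl groups, C3 and C4 are the carbons of the enal.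
4. The silyl triflate comes from 5-methoxyresorcinol: bis-MOM ether, lithiation and prenylation between the MOM groups, deprotection, mono-MOM ether, N-isopropyl carbamate, carbamate-directed silylation, carbamate to triflate.
5. Ring order: the benzene ring is bought, the pyran ring is the only ring made (key step), and the 4-hydroxyphenyl ring is attached afterwards together with the ketone carbon.

Key step: step 8

Remark: alkylation of free 5-methoxyresorcinol with prenyl bromide would not distinguish C2 from C4/C6, so the prenyl group is placed by lithiation of the bis-MOM ether; the target has no stereocentre, and intermediates 17 and 24, which carry one, are racemic.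

**Route**

Step 1
Reactants: 1 5-methoxyresorcinol
Product: 2 1-methoxy-3,5-bis(methoxymethoxy)benzene
Conditions: NaH (2.4 equiv), DMF, 0 °C; MOMCl (2.4 equiv), 0 °C → rt
Reagents that add atoms: chloromethyl methyl ether (MOMCl), COCCl
Why: Double Williamson-type O-alkylation of the phenoxides with the reactive α-chloro ether should give the bis-acetal, which protects both phenols and supplies two strong directing groups for step 2.

Step 2
Reactants: 2 1-methoxy-3,5-bis(methoxymethoxy)benzene; 3 prenyl bromide
Product: 5 5-methoxy-1,3-bis(methoxymethoxy)-2-(3-methylbut-2-enyl)benzene, via aryllithium 4 (not isolated)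
Conditions: n-BuLi (1.1 equiv), THF, 0 °C, 1 h; then 3, −78 °C → rt
Reagents that add atoms: none
Why: Directed ortho-metalation should take place at the carbon between the two MOM ethers, where two acetal oxygens hold the lithium (the other ring positions have one MOM and one methoxy neighbour), and the aryllithium is then alkylated at the primary carbon of prenyl bromide in an SN2 reaction.

Step 3
Reactants: 5 5-methoxy-1,3-bis(methoxymethoxy)-2-(3-methylbut-2-enyl)benzene
Product: 6 5-methoxy-2-(3-methylbut-2-enyl)benzene-1,3-diol
Conditions: HCl (1 M in MeOH), rt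
Reagents that add atoms: none
Why: Acid-catalysed acetal solvolysis (transacetalisation to dimethoxymethane) should free both phenols, and dilute methanolic HCl at room temperature should be too mild for the phenol to add across the trisubstituted alkene.

Step 4
Reactants: 6 5-methoxy-2-(3-methylbut-2-enyl)benzene-1,3-diol
Product: 7 5-methoxy-3-(methoxymethoxy)-2-(3-methylbut-2-enyl)phenol
Conditions: NaH (1.0 equiv), DMF, 0 °C; MOMCl (1.0 equiv), 0 °C → rt
Reagents that add atoms: chloromethyl methyl ether (MOMCl), COCCl
Why: Williamson-type mono-O-alkylation through the monosodium salt should give a single mono-ether because the two hydroxyl groups of the symmetrical diol are equivalent; the diol 6 and bis-ether 5 that accompany it are returned to steps 4 and 3.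

Step 5
Reactants: 7 5-methoxy-3-(methoxymethoxy)-2-(3-methylbut-2-enyl)phenol
Product: 8 5-methoxy-3-(methoxymethoxy)-2-(3-methylbut-2-enyl)phenyl N-(propan-2-yl)carbamate
Conditions: i-PrNCO (1.5 equiv), Et3N (0.2 equiv), CH2Cl2, rt
Reagents that add atoms: isopropyl isocyanate, CC(C)N=C=O
Why: Base-catalysed addition of the phenol to the isocyanate (carbamoylation) should give the N-isopropyl carbamate, which serves first as ortho-directing group and then as the precursor of the leaving group.

Step 6
Reactants: 8 5-methoxy-3-(methoxymethoxy)-2-(3-methylbut-2-enyl)phenyl N-(propan-2-yl)carbamate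
Product: 12 3-methoxy-5-(methoxymethoxy)-6-(3-methylbut-2-enyl)-2-(trimethylsilyl)phenyl N-(propan-2-yl)carbamate, via N-silyl carbamate 9 (not isolated), via aryllithium 10 (not isolated), via N-silyl C-silyl carbamate 11 (not isolated)
Conditions: TBSOTf (1.05 equiv), TMEDA, Et2O, 0 °C → rt; n-BuLi (2 equiv), TMEDA, −78 °C; TMSCl, −78 °C → rt; cold aq. NaHSO4 work-up
Reagents that add atoms: chlorotrimethylsilane, C[Si](C)(C)Cl
Why: Directed ortho-metalation of the carbamate, whose N–H is masked in the flask as the N-silyl derivative, should occur at the only free position ortho to the carbamate, which is also flanked by the methoxy group; TMSCl traps the aryllithium at −78 °C before an anionic Fries rearrangement can set in, and the N–Si bond is hydrolysed on work-up.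

Step 7
Reactants: 12 3-methoxy-5-(methoxymethoxy)-6-(3-methylbut-2-enyl)-2-(trimethylsilyl)phenyl N-(propan-2-yl)carbamate
Product: 14 3-methoxy-5-(methoxymethoxy)-6-(3-methylbut-2-enyl)-2-(trimethylsilyl)phenyl trifluoromethanesulfonate, via silylphenol 13 (not isolated)
Conditions: Et2NH, DBU, MeCN, 40 °C; then PhNTf2, rt → 40 °C (one pot)
Reagents that add atoms: N-phenylbis(trifluoromethanesulfonimide), O=S(=O)(N(c1ccccc1)S(=O)(=O)C(F)(F)F)C(F)(F)F
Why: E1cB cleavage of the N–H carbamate by DBU expels isopropyl isocyanate (scavenged by Et2NH as the urea) and leaves the phenoxide, which is O-sulfonylated in the same flask to the ortho-silyl aryl triflate.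

Step 8
Reactants: 14 3-methoxy-5-(methoxymethoxy)-6-(3-methylbut-2-enyl)-2-(trimethylsilyl)phenyl trifluoromethanesulfonate; 15 3-methylbut-2-enal
Product: 19 5-methoxy-7-(methoxymethoxy)-2,2-dimethyl-8-(3-methylbut-2-enyl)-2H-chromene, via aryne 16 (not isolated), via benzoxete 17 (not isolated), via ortho-quinone methide 18 (not isolated)
Conditions: CsF (3 equiv), 15 (5 equiv), MeCN, rt → 50 °C
Reagents that add atoms: none
Why: Fluoride attacks the silicon of 14 and triflate leaves to give aryne 16; the carbonyl oxygen of 15 adds to the aryne carbon that becomes C8a and the aryl anion left at C4a closes on the carbonyl carbon (stepwise formal [2+2]) to benzoxete 17. Ring 17 opens by 4π electrocyclic cleavage to ortho-quinone methide 18, whose 1-oxatriene (O1=C8a–C4a=C4–C3=C2) closes thermally by disrotatory oxa-6π electrocyclization, which forms the O1–C2 bond and the six-membered pyran ring and restores the aromatic ring. The closest known reaction type is the fluoride-induced annulation of ortho-silyl aryl triflates with α,β-unsaturated aldehydes to 2H-chromenes, here applied to a more substituted alkoxyaryne and a β,β-dimethyl enal. No stereocentre is formed, because C2 carries two methyl groups. The step needs oxygen at C8a and carbon at C4a: the methoxy group on C5 polarizes the aryne inductively so that the nucleophile attacks the remote carbon and the negative charge develops beside the methoxy group, and the same methoxy group holds the alkenyl arm of 18 on the carbonyl side, where it can cyclize. The enal is used in excess so that carbonyl addition outruns ene reactions of the aryne with the allylic hydrogens of the prenyl groups.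

Step 9
Reactants: 20 4-hydroxybenzoic acid
Product: 21 4-hydroxy-N-methoxy-N-methylbenzamide
Conditions: MeNH(OMe)·HCl, EDC·HCl, HOBt, Et3N, DMF, 0 °C → rt
Reagents that add atoms: N,O-dimethylhydroxylamine hydrochloride, CNOC.Cl
Why: Carbodiimide-mediated amide coupling through the HOBt active ester should give the Weinreb amide without protection of the phenol, because the amine is much the better nucleophile.

Step 10
Reactants: 21 4-hydroxy-N-methoxy-N-methylbenzamide
Product: 22 N-methoxy-4-(methoxymethoxy)-N-methylbenzamide
Conditions: NaH (1.1 equiv), DMF, 0 °C; MOMCl (1.1 equiv), 0 °C → rt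
Reagents that add atoms: chloromethyl methyl ether (MOMCl), COCCl
Why: Williamson-type O-alkylation of the phenoxide should give the aryl MOM ether, which tolerates the aryllithium of step 11 and leaves together with the other MOM group in step 12.

Step 11
Reactants: 19 5-methoxy-7-(methoxymethoxy)-2,2-dimethyl-8-(3-methylbut-2-enyl)-2H-chromene; 22 N-methoxy-4-(methoxymethoxy)-N-methylbenzamide
Product: 25 [5-methoxy-7-(methoxymethoxy)-2,2-dimethyl-8-(3-methylbut-2-enyl)-2H-chromen-6-yl][4-(methoxymethoxy)phenyl]methanone, via aryllithium 23 (not isolated), via tetrahedral lithium adduct 24 (not isolated)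
Conditions: n-BuLi (1.2 equiv), TMEDA, THF, −78 → −20 °C; then 22, −78 °C → rt; H2O quench
Reagents that add atoms: none
Why: Directed ortho-metalation should occur at C6, the only aromatic C–H of 19 and flanked by the methoxy and MOM oxygens, and acyl substitution on the Weinreb amide then gives the ketone, over-addition being blocked because the chelated tetrahedral adduct 24 persists until the aqueous quench.

Step 12
Reactants: 25 [5-methoxy-7-(methoxymethoxy)-2,2-dimethyl-8-(3-methylbut-2-enyl)-2H-chromen-6-yl][4-(methoxymethoxy)phenyl]methanone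
Product: 26 vismiaphenone F, (4-hydroxyphenyl)[7-hydroxy-5-methoxy-2,2-dimethyl-8-(3-methylbut-2-enyl)-2H-chromen-6-yl]methanone
Conditions: HCl (2 M in MeOH), rt → 40 °C
Reagents that add atoms: none
Why: Acid-catalysed solvolysis of both aryl MOM acetals should give the target, and the C7 hydroxyl that is set free is hydrogen-bonded to the ketone, which should keep it from adding to the C8 prenyl group under these mild conditions.

**Compound list**

1 | 5-methoxyresorcinol (5-methoxybenzene-1,3-diol) | COc1cc(O)cc(O)c1 | starting material
2 | 1-methoxy-3,5-bis(methoxymethoxy)benzene | COCOc1cc(OC)cc(OCOC)c1 | intermediate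
3 | prenyl bromide (1-bromo-3-methylbut-2-ene) | CC(C)=CCBr | starting material
4 | [4-methoxy-2,6-bis(methoxymethoxy)phenyl]lithium (not isolated) | [Li]c1c(OCOC)cc(OC)cc1OCOC | intermediate
5 | 5-methoxy-1,3-bis(methoxymethoxy)-2-(3-methylbut-2-enyl)benzene | COCOc1cc(OC)cc(OCOC)c1CC=C(C)C | intermediate
6 | 5-methoxy-2-(3-methylbut-2-enyl)benzene-1,3-diol | COc1cc(O)c(CC=C(C)C)c(O)c1 | intermediate
7 | 5-methoxy-3-(methoxymethoxy)-2-(3-methylbut-2-enyl)phenol | COc1cc(O)c(CC=C(C)C)c(OCOC)c1 | intermediate
8 | 5-methoxy-3-(methoxymethoxy)-2-(3-methylbut-2-enyl)phenyl N-(propan-2-yl)carbamate | COc1cc(OC(=O)NC(C)C)c(CC=C(C)C)c(OCOC)c1 | intermediate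
9 | N-(tert-butyldimethylsilyl) derivative of carbamate 8 (not isolated) | COc1cc(OC(=O)N(C(C)C)[Si](C)(C)C(C)(C)C)c(CC=C(C)C)c(OCOC)c1 | intermediate
10 | aryllithium from 9, lithium on the ring carbon between the carbamate and methoxy groups (not isolated) | COc1cc(OCOC)c(CC=C(C)C)c(OC(=O)N(C(C)C)[Si](C)(C)C(C)(C)C)c1[Li] | intermediate
11 | N-(tert-butyldimethylsilyl) derivative of carbamate 12 (not isolated) | COc1cc(OCOC)c(CC=C(C)C)c(OC(=O)N(C(C)C)[Si](C)(C)C(C)(C)C)c1[Si](C)(C)C | intermediate
12 | 3-methoxy-5-(methoxymethoxy)-6-(3-methylbut-2-enyl)-2-(trimethylsilyl)phenyl N-(propan-2-yl)carbamate | COc1cc(OCOC)c(CC=C(C)C)c(OC(=O)NC(C)C)c1[Si](C)(C)C | intermediate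
13 | 3-methoxy-5-(methoxymethoxy)-6-(3-methylbut-2-enyl)-2-(trimethylsilyl)phenol (not isolated) | COc1cc(OCOC)c(CC=C(C)C)c(O)c1[Si](C)(C)C | intermediate
14 | 3-methoxy-5-(methoxymethoxy)-6-(3-methylbut-2-enyl)-2-(trimethylsilyl)phenyl trifluoromethanesulfonate | COc1cc(OCOC)c(CC=C(C)C)c(OS(=O)(=O)C(F)(F)F)c1[Si](C)(C)C | intermediate
15 | 3-methylbut-2-enal | CC(C)=CC=O | starting material
16 | 3-methoxy-5-(methoxymethoxy)-6-(3-methylbut-2-enyl)benzyne (not isolated) | COC1=CC(OCOC)=C(CC=C(C)C)C#C1 | intermediate
17 | 3-methoxy-5-(methoxymethoxy)-6-(3-methylbut-2-enyl)-2-(2-methylprop-1-enyl)-2H-benzo[b]oxete, racemic (not isolated) | COc1cc(OCOC)c(CC=C(C)C)c2OC(C=C(C)C)c12 | intermediate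
18 | (6Z)-5-methoxy-3-(methoxymethoxy)-2-(3-methylbut-2-enyl)-6-(3-methylbut-2-enylidene)cyclohexa-2,4-dien-1-one (not isolated) | COC1=CC(OCOC)=C(CC=C(C)C)C(=O)/C1=C\C=C(C)C | intermediate
19 | 5-methoxy-7-(methoxymethoxy)-2,2-dimethyl-8-(3-methylbut-2-enyl)-2H-chromene | COc1cc(OCOC)c(CC=C(C)C)c2OC(C)(C)C=Cc12 | intermediate
20 | 4-hydroxybenzoic acid | O=C(O)c1ccc(O)cc1 | starting material
21 | 4-hydroxy-N-methoxy-N-methylbenzamide | CON(C)C(=O)c1ccc(O)cc1 | intermediate
22 | N-methoxy-4-(methoxymethoxy)-N-methylbenzamide | COCOc1ccc(cc1)C(=O)N(C)OC | intermediate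
23 | [5-methoxy-7-(methoxymethoxy)-2,2-dimethyl-8-(3-methylbut-2-enyl)-2H-chromen-6-yl]lithium (not isolated) | [Li]c1c(OC)c2C=CC(C)(C)Oc2c(CC=C(C)C)c1OCOC | intermediate
24 | lithium [5-methoxy-7-(methoxymethoxy)-2,2-dimethyl-8-(3-methylbut-2-enyl)-2H-chromen-6-yl][4-(methoxymethoxy)phenyl][methoxy(methyl)amino]methanolate, racemic (not isolated) | COCOc1ccc(cc1)C(O[Li])(N(C)OC)c1c(OC)c2C=CC(C)(C)Oc2c(CC=C(C)C)c1OCOC | intermediate
25 | [5-methoxy-7-(methoxymethoxy)-2,2-dimethyl-8-(3-methylbut-2-enyl)-2H-chromen-6-yl][4-(methoxymethoxy)phenyl]methanone | COCOc1ccc(cc1)C(=O)c1c(OC)c2C=CC(C)(C)Oc2c(CC=C(C)C)c1OCOC | intermediate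
26 | vismiaphenone F, (4-hydroxyphenyl)[7-hydroxy-5-methoxy-2,2-dimethyl-8-(3-methylbut-2-enyl)-2H-chromen-6-yl]methanone | COc1c2c(c(CC=C(C)C)c(O)c1C(=O)c1ccc(O)cc1)OC(C)(C)C=C2 | target

**Step count**

Total: 12 steps. Longest linear sequence: 10 steps (steps 1–8, 11, 12); steps 9 and 10 make the amide 22.

**Steps most likely to fail**

Step 8. The electron-rich aryne, flanked on both sides, may be consumed by fluoride addition or by ene reaction with allylic hydrogens of a prenyl group or of the enal before the weakly nucleophilic carbonyl oxygen adds, or the oxygen may add at the wrong aryne carbon. The fallback sets out from phenol 7, which already carries the future O1 on the future C8a and a free ortho C–H at the future C4a. Condensation of 7 with 3-methylbut-2-enal 15 in pyridine at 140 °C (or with ethylenediammonium diacetate as catalyst in refluxing xylene) should proceed by ortho C-alkylation, dehydration to the same ortho-quinone methide and oxa-6π closure. It comes back to the route at chromene 19; no new compound is made on the way (F0).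

Step 6. Metalation may go to the ring carbon between the methoxy and MOM groups instead of the carbon beside the carbamate, or the silyl triflate may attack the MOM acetal, so that silicon ends up at the wrong place or the protecting group is lost. The fallback sets out from diol 6 and silylates before the two oxygens are differentiated, so that no MOM group is present during the metalation. Both hydroxyl groups are carbamoylated with isopropyl isocyanate to give 5-methoxy-2-(3-methylbut-2-enyl)-1,3-phenylene bis[N-(propan-2-yl)carbamate] F1. Double N-silylation (TBSOTf, TMEDA), one ring lithiation (n-BuLi, −78 °C) and TMSCl should give the mono-silylated bis(carbamate) 5-methoxy-2-(3-methylbut-2-enyl)-4-(trimethylsilyl)-1,3-phenylene bis[N-(propan-2-yl)carbamate] F2; the two ring C–H bonds of F1 are equivalent and each lies between a carbamate and the methoxy group. Et2NH and DBU remove both carbamates to give 5-methoxy-2-(3-methylbut-2-enyl)-4-(trimethylsilyl)benzene-1,3-diol F3. MOMCl (1 equiv) with i-Pr2NEt should then protect the hydroxyl that has only one ortho substituent, the other being shielded by the silyl and prenyl groups. This gives silylphenol 13, where the fallback comes back to the route; 13 is isolated and triflated with PhNTf2 and DBU to 14.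

Step 11. Addition of the doubly ortho-substituted aryllithium to the electron-rich Weinreb amide may be slow, so that deprotonation of the N-methoxy group (loss of formaldehyde) and proton return to 19 take over. The fallback sets out from chromene 19: lithiation as in step 11 and addition to 4-(methoxymethoxy)benzaldehyde F4 (from 4-hydroxybenzaldehyde, NaH, MOMCl) should give the diaryl carbinol [5-methoxy-7-(methoxymethoxy)-2,2-dimethyl-8-(3-methylbut-2-enyl)-2H-chromen-6-yl][4-(methoxymethoxy)phenyl]methanol F5. Oxidation of the doubly benzylic alcohol with MnO2 in CH2Cl2 (or with Dess–Martin periodinane) comes back to the route at ketone 25.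

**Further compounds**

F0 | step 8 | none | none
F1 | step 6 | 5-methoxy-2-(3-methylbut-2-enyl)-1,3-phenylene bis[N-(propan-2-yl)carbamate] | COc1cc(OC(=O)NC(C)C)c(CC=C(C)C)c(OC(=O)NC(C)C)c1
F2 | step 6 | 5-methoxy-2-(3-methylbut-2-enyl)-4-(trimethylsilyl)-1,3-phenylene bis[N-(propan-2-yl)carbamate] | COc1cc(OC(=O)NC(C)C)c(CC=C(C)C)c(OC(=O)NC(C)C)c1[Si](C)(C)C
F3 | step 6 | 5-methoxy-2-(3-methylbut-2-enyl)-4-(trimethylsilyl)benzene-1,3-diol | COc1cc(O)c(CC=C(C)C)c(O)c1[Si](C)(C)C
F4 | step 11 | 4-(methoxymethoxy)benzaldehyde | COCOc1ccc(C=O)cc1
F5 | step 11 | [5-methoxy-7-(methoxymethoxy)-2,2-dimethyl-8-(3-methylbut-2-enyl)-2H-chromen-6-yl][4-(methoxymethoxy)phenyl]methanol, racemic | COCOc1ccc(cc1)C(O)c1c(OC)c2C=CC(C)(C)Oc2c(CC=C(C)C)c1OCOC
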